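Retrosynthesis (labdane numbering): the 3-acetate and the C19 and C15 acids go back to a silylated 3β,19-diol methyl ester; C8=C17 with C9–H goes back to a Δ8 C17 carbinol (reductive allylic transposition); the chain is cut at C13–C16 and C11–C12; C5–H comes from C5=C6.
Enabling feature: ring B then carries C10 (quaternary, C20), C9 (bearing C11) and C8 (bearing C17) in a row beside C5=C6. This is the imprint of a [4+2] between the ring-A diene C10=C5–C6=C7 and an alkyne C8≡C9 flanked by C11 and C17, so C7–C8 and C9–C10 are cut together.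
Ring A is cut at C5–C6 (vinyl coupling), C10–C20 (enolate methylation) and C4–C19 (hydroxymethylation), back to 2-methylcyclohexane-1,3-dione.
Forward order: ring A (steps 1–7), ynal (steps 8–9), ring B by cycloaddition (step 10), trans ring fusion (step 11), chain C12–C16 (steps 12–16), C8=C17 and C9–H (steps 17–18), oxidation states and acetate (steps 19–22).
Stereochemistry: C3 and C4 from a catalytic enantioselective desymmetrising reduction; C10 from the diene face left open by the pseudo-axial C19 arm; C5 and C9 from hydrogen delivery to the α face; 13E from a Z-enol phosphate substituted with retention.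

Key step: step 10

Remark: labdane numbering is used for all intermediates (C18 = 4α-methyl, C19 = 4β carbon, C20 on C10, C17 on C8); TBS = tert-butyldimethylsilyl, TIPS = triisopropylsilyl.
Assumption: O3 and O19 are carried as two separate silyl ethers and not as a cyclic acetal, because a six-membered ring across them would favour the half-chair with C19 pseudo-equatorial and would turn the dienophile to the β face.

Step 1
Reactants: 1 2-methylcyclohexane-1,3-dione; 2 formaldehyde
Product: 3 2-(hydroxymethyl)-2-methylcyclohexane-1,3-dione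
Conditions: 37% aq. CH2O, H2O, rt
Reagents that add atoms: none
Why: Aldol-type hydroxymethylation of the doubly activated C–H of a 2-alkyl-1,3-dione, which stops at the mono-adduct because no acidic hydrogen remains between the carbonyl groups; no stereocentre is formed.

Step 2
Reactants: 3 2-(hydroxymethyl)-2-methylcyclohexane-1,3-dione
Product: 4 2-[(tert-butyldimethylsilyloxy)methyl]-2-methylcyclohexane-1,3-dione
Conditions: TBSCl, imidazole, DMF, 0 °C → rt
Reagents that add atoms: tert-butyl(chloro)dimethylsilane, CC(C)(C)[Si](C)(C)Cl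
Why: Standard silylation of a primary alcohol under conditions mild enough to avoid retro-aldol loss of formaldehyde; the bulky silyloxymethyl arm later differentiates the two faces of the dione.

Step 3
Reactants: 4 2-[(tert-butyldimethylsilyloxy)methyl]-2-methylcyclohexane-1,3-dione
Product: 5 (2S,3S)-2-[(tert-butyldimethylsilyloxy)methyl]-3-hydroxy-2-methylcyclohexan-1-one (hydroxyl cis to the silyloxymethyl arm)
Conditions: (R)-2-methyl-CBS-oxazaborolidine [(R)-tetrahydro-1-methyl-3,3-diphenyl-1H,3H-pyrrolo[1,2-c][1,3,2]oxazaborole] (0.2 equiv), catecholborane (1.1 equiv), PhNEt2, toluene, −60 °C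
Reagents that add atoms: none
Why: Corey–Bakshi–Shibata reduction used as a desymmetrisation, in which the oxazaborolidine selects one of the two enantiotopic carbonyl groups and hydride arrives anti to the silyloxymethyl arm, so that the C3 carbinol (S) ends cis to C19 and the quaternary C4 (S) is fixed in the same event.

Step 4
Reactants: 5 (2S,3S)-2-[(tert-butyldimethylsilyloxy)methyl]-3-hydroxy-2-methylcyclohexan-1-one
Product: 6 (2S,3S)-2-[(tert-butyldimethylsilyloxy)methyl]-2-methyl-3-(triisopropylsilyloxy)cyclohexan-1-one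
Conditions: TIPSOTf, 2,6-lutidine, CH2Cl2, −78 → 0 °C
Reagents that add atoms: triisopropylsilyl trifluoromethanesulfonate, CC(C)[Si](OS(=O)(=O)C(F)(F)F)(C(C)C)C(C)C
Why: Silylation of a hindered secondary alcohol with a silyl triflate and a hindered pyridine base, which caps the β-hydroxy ketone against retro-aldol cleavage and installs the bulky group that later biases ring A.

Step 5
Reactants: 6 (2S,3S)-2-[(tert-butyldimethylsilyloxy)methyl]-2-methyl-3-(triisopropylsilyloxy)cyclohexan-1-one
Product: 7 (2S,3S)-2-[(tert-butyldimethylsilyloxy)methyl]-2,6-dimethyl-3-(triisopropylsilyloxy)cyclohexan-1-one (mixture of C6 epimers)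
Conditions: LiN(i-Pr)2, THF, −78 °C; MeI, −78 → −20 °C
Reagents that add atoms: iodomethane, CI
Why: Kinetic lithium enolate alkylation in which deprotonation can occur only at C10 because C4 is quaternary, so that methyl iodide introduces C20; the configuration of the new centre is irrelevant since C10 becomes sp2 in step 6.

Step 6
Reactants: 7 (2S,3S)-2-[(tert-butyldimethylsilyloxy)methyl]-2,6-dimethyl-3-(triisopropylsilyloxy)cyclohexan-1-one
Product: 8 (5S,6S)-6-[(tert-butyldimethylsilyloxy)methyl]-2,6-dimethyl-5-(triisopropylsilyloxy)cyclohex-1-en-1-yl trifluoromethanesulfonate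
Conditions: KN(SiMe3)2, THF, −78 → 0 °C; PhNTf2, −78 °C → rt
Reagents that add atoms: N-phenylbis(trifluoromethanesulfonimide), O=S(=O)(N(c1ccccc1)S(=O)(=O)C(F)(F)F)C(F)(F)F
Why: Enol triflate formation from the only possible (tetrasubstituted) potassium enolate and N-phenyltriflimide, as established for 2,2,6-trisubstituted cyclohexanones.

Step 7
Reactants: 8 (5S,6S)-6-[(tert-butyldimethylsilyloxy)methyl]-2,6-dimethyl-5-(triisopropylsilyloxy)cyclohex-1-en-1-yl trifluoromethanesulfonate; 9 tributyl(vinyl)stannane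
Product: 10 tert-butyl{[(1S,6S)-1,3-dimethyl-6-(triisopropylsilyloxy)-2-vinylcyclohex-2-en-1-yl]methoxy}dimethylsilane (ring-A diene C10=C5–C6=C7)
Conditions: Pd(PPh3)4 (5 mol%), LiCl (3 equiv), THF, 70 °C
Reagents that add atoms: none
Why: Stille coupling of a vinyl triflate with a vinylstannane under zerovalent palladium catalysis with LiCl, a reaction established for 2,6,6-trisubstituted cyclohexenyl triflates, which forms C5–C6 and completes the diene.

Step 8
Reactants: 11 but-2-yne-1,4-diol
Product: 12 4-(tert-butyldimethylsilyloxy)but-2-yn-1-ol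
Conditions: NaH (1.0 equiv), THF, 0 °C; TBSCl (1.0 equiv), rt
Reagents that add atoms: tert-butyl(chloro)dimethylsilane, CC(C)(C)[Si](C)(C)Cl
Why: Monosilylation of a symmetrical diol through its monosodium alkoxide, a standard way to differentiate the two ends of but-2-yne-1,4-diol.

Step 9
Reactants: 12 4-(tert-butyldimethylsilyloxy)but-2-yn-1-ol
Product: 13 4-(tert-butyldimethylsilyloxy)but-2-ynal
Conditions: MnO2 (10 equiv), CH2Cl2, rt
Reagents that add atoms: none
Why: MnO2 oxidation of a propargylic alcohol to the ynal, selective and non-acidic so that the silyl ether is untouched.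

Step 10
Reactants: 10 tert-butyl{[(1S,6S)-1,3-dimethyl-6-(triisopropylsilyloxy)-2-vinylcyclohex-2-en-1-yl]methoxy}dimethylsilane; 13 4-(tert-butyldimethylsilyloxy)but-2-ynal
Product: 14 17,19-bis(tert-butyldimethylsilyloxy)-3β-(triisopropylsilyloxy)-12,13,14,15,16-pentanorlabda-5,8-dien-11-al (10β-methyl)
Conditions: 13 (3 equiv), 2,6-di-tert-butyl-4-methylphenol (5 mol%), toluene (2 M), 110 °C, sealed tube
Reagents that add atoms: none
Why: A thermal, concerted but asynchronous [4+2] cycloaddition between the electron-rich semicyclic diene and the ynal, the closest known reaction type being the Diels–Alder addition of acetylenic esters and aldehydes to 2,6,6-trisubstituted 1-vinylcyclohexenes used for drimanes. Ring B closes as a six-membered carbocycle in an intermolecular [4+2] mode of closure, C7–C8 and C9–C10 forming in one step and leaving a cyclohexa-1,4-diene (C5=C6, C8=C9). C10 is the only new stereocentre and is controlled by ring A: in the half-chair with the bulky 3β-OTIPS group equatorial, the C19 silyloxymethyl arm on C4 is pseudo-axial over the β face, so the ynal bonds to the α face and C20 ends β, cis to C19. The ring-flipped half-chair offers no open face (pseudo-axial C18 methyl below, axial OTIPS above), which is why the two oxygens are kept as separate bulky ethers. The step needs regioselectivity, secured by the polarised ynal and by sterics: the unsubstituted terminus C7 bonds in advance to the β-carbon (C8, bearing C17) and the tetrasubstituted C10 to the α-carbon (C9, bearing the aldehyde C11). Only a slim, rod-shaped dienophile such as an alkyne can approach the hindered terminus, and excess ynal with a radical inhibitor compensates for its thermal loss.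

Step 11
Reactants: 14 17,19-bis(tert-butyldimethylsilyloxy)-3β-(triisopropylsilyloxy)-12,13,14,15,16-pentanorlabda-5,8-dien-11-al
Product: 15 (5α)-17,19-bis(tert-butyldimethylsilyloxy)-3β-(triisopropylsilyloxy)-12,13,14,15,16-pentanorlabd-8-en-11-al (trans-fused)
Conditions: H2 (3 atm), 10% Pd/C, EtOAc, rt
Reagents that add atoms: none
Why: Heterogeneous catalytic hydrogenation in which the trisubstituted C5=C6 bond is reduced in preference to the tetrasubstituted, aldehyde-conjugated C8=C9 bond and hydrogen adds from the α face opposite the axial C20 methyl and C19 arm, giving the 5α-H trans ring fusion as known for drimane 5,8-dienes.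

Step 12
Reactants: 15 (5α)-17,19-bis(tert-butyldimethylsilyloxy)-3β-(triisopropylsilyloxy)-12,13,14,15,16-pentanorlabd-8-en-11-al
Product: 16 (5α)-17,19-bis(tert-butyldimethylsilyloxy)-3β-(triisopropylsilyloxy)-12,13,14,15,16-pentanorlabd-8-en-11-ol
Conditions: NaBH4, CeCl3·7H2O, MeOH, 0 °C
Reagents that add atoms: none
Why: Luche 1,2-reduction of the hindered enal to the primary allylic alcohol at C11 without touching the tetrasubstituted alkene or the silyl ethers.

Step 13
Reactants: 16 (5α)-17,19-bis(tert-butyldimethylsilyloxy)-3β-(triisopropylsilyloxy)-12,13,14,15,16-pentanorlabd-8-en-11-ol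
Product: 17 (5α)-11-bromo-17,19-bis(tert-butyldimethylsilyloxy)-3β-(triisopropylsilyloxy)-12,13,14,15,16-pentanorlabd-8-ene
Conditions: CBr4, PPh3, 2,6-lutidine, CH2Cl2, 0 °C
Reagents that add atoms: tetrabromomethane, BrC(Br)(Br)Br
Why: Appel bromination of a primary allylic alcohol under neutral conditions that the three silyl ethers tolerate.

Step 14
Reactants: 17 (5α)-11-bromo-17,19-bis(tert-butyldimethylsilyloxy)-3β-(triisopropylsilyloxy)-12,13,14,15,16-pentanorlabd-8-ene; 18 methyl acetoacetate
Product: 19 methyl 17,19-bis(tert-butyldimethylsilyloxy)-13-oxo-3β-(triisopropylsilyloxy)-16-norlabd-8-en-15-oate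
Conditions: 18, LiN(i-Pr)2 (2.1 equiv), THF, 0 °C; then 17, 0 °C → rt; aq. NH4Cl
Reagents that add atoms: none
Why: γ-Alkylation of the acetoacetate dianion by a primary allylic bromide (SN2 at C11), which forms C11–C12 and delivers the β-keto ester carrying C12–C15.

Step 15
Reactants: 19 methyl 17,19-bis(tert-butyldimethylsilyloxy)-13-oxo-3β-(triisopropylsilyloxy)-16-norlabd-8-en-15-oate
Product: 20 methyl (13Z)-17,19-bis(tert-butyldimethylsilyloxy)-13-(diethoxyphosphoryloxy)-3β-(triisopropylsilyloxy)-16-norlabda-8,13-dien-15-oate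
Conditions: NaH, Et2O, 0 °C; ClP(O)(OEt)2, 0 °C → rt
Reagents that add atoms: diethyl chlorophosphate, CCOP(=O)(Cl)OCC
Why: O-Phosphorylation of the chelated sodium enolate of the β-keto ester in ether, which is known to give the Z-enol phosphate with the phosphate cis to the ester.

Step 16
Reactants: 20 methyl (13Z)-17,19-bis(tert-butyldimethylsilyloxy)-13-(diethoxyphosphoryloxy)-3β-(triisopropylsilyloxy)-16-norlabda-8,13-dien-15-oate
Product: 21 methyl (13E)-17,19-bis(tert-butyldimethylsilyloxy)-3β-(triisopropylsilyloxy)labda-8,13-dien-15-oate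
Conditions: Me2CuLi (from MeLi and CuI), Et2O, −78 → −45 °C
Reagents that add atoms: lithium dimethylcuprate, [Li+].C[Cu-]C
Why: Addition–elimination of the dimethylcuprate on the β-phosphoryloxy enoate with retention of geometry, which installs C16 and fixes the 13E double bond, allylic silyl ethers being inert to the cuprate at low temperature.

Step 17
Reactants: 21 methyl (13E)-17,19-bis(tert-butyldimethylsilyloxy)-3β-(triisopropylsilyloxy)labda-8,13-dien-15-oate
Product: 22 methyl (13E)-17,19-dihydroxy-3β-(triisopropylsilyloxy)labda-8,13-dien-15-oate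
Conditions: HF·pyridine, pyridine, THF, 0 °C → rt
Reagents that add atoms: none
Why: Buffered fluoride desilylation that removes the two primary TBS ethers (C17, C19) and leaves the hindered secondary TIPS ether at O3, a standard primary-versus-secondary silyl differentiation.

Step 18
Reactants: 22 methyl (13E)-17,19-dihydroxy-3β-(triisopropylsilyloxy)labda-8,13-dien-15-oate
Product: 25 methyl (13E)-19-hydroxy-3β-(triisopropylsilyloxy)labda-8(17),13-dien-15-oate (9α-H), via sulfonylhydrazine adduct 23 (not isolated), via allylic diazene 24 (not isolated)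
Conditions: PPh3, diethyl azodicarboxylate, 2-nitrobenzenesulfonylhydrazide, THF, −30 °C → rt
Reagents that add atoms: none
Why: Reductive allylic transposition in which Mitsunobu displacement of the unhindered allylic C17 hydroxyl by the sulfonylhydrazide (the neopentyl C19 hydroxyl cannot be displaced), loss of sulfinic acid to the monoalkyl diazene and retro-ene loss of N2 move the double bond to C8=C17 and deliver hydrogen to C9 from the α face, anti to the axial C20 methyl, so that the side chain ends equatorial (9α-H).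

Step 19
Reactants: 25 methyl (13E)-19-hydroxy-3β-(triisopropylsilyloxy)labda-8(17),13-dien-15-oate
Product: 26 methyl (13E)-19-oxo-3β-(triisopropylsilyloxy)labda-8(17),13-dien-15-oate
Conditions: Dess–Martin periodinane, CH2Cl2, 0 °C → rt
Reagents that add atoms: none
Why: Dess–Martin oxidation of the neopentyl primary alcohol to the C19 aldehyde, which has no α-hydrogen and so can neither epimerise nor eliminate.

Step 20
Reactants: 26 methyl (13E)-19-oxo-3β-(triisopropylsilyloxy)labda-8(17),13-dien-15-oate
Product: 27 (13E)-15-methoxy-15-oxo-3β-(triisopropylsilyloxy)labda-8(17),13-dien-19-oic acid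
Conditions: NaClO2, NaH2PO4, 2-methyl-2-butene, t-BuOH/H2O, rt
Reagents that add atoms: sodium chlorite, [Na+].[O-]Cl=O
Why: Pinnick oxidation of the hindered aldehyde to the C19 carboxylic acid, with 2-methyl-2-butene as hypochlorite scavenger to protect both alkenes.

Step 21
Reactants: 27 (13E)-15-methoxy-15-oxo-3β-(triisopropylsilyloxy)labda-8(17),13-dien-19-oic acid
Product: 29 (13E)-3β-hydroxylabda-8(17),13-diene-15,19-dioic acid (3β-hydroxyagathic acid), via hydroxy acid methyl ester 28 (not isolated)
Conditions: Bu4NF, THF, 60 °C; then LiOH, MeOH/H2O, rt; HCl to pH 3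
Reagents that add atoms: lithium hydroxide, [Li+].[OH-]
Why: Fluoride cleavage of the TIPS ether followed in the same flask by saponification of the C15 methyl ester, with no stereocentre at risk because C4 is quaternary and the enoate meets only mild hydroxide.

Step 22
Reactants: 29 (13E)-3β-hydroxylabda-8(17),13-diene-15,19-dioic acid
Product: 30 3β-acetoxy-agathic acid [(13E)-3β-acetoxylabda-8(17),13-diene-15,19-dioic acid]
Conditions: Ac2O, pyridine, 4-(dimethylamino)pyridine (cat.), rt; aq. NaHCO3, then pH 3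
Reagents that add atoms: acetic anhydride, CC(=O)OC(C)=O
Why: O-Acetylation of the equatorial 3β-hydroxyl with acetic anhydride and pyridine, the aqueous bicarbonate work-up returning both carboxylic acids in free form.

Compound list
1 | 2-methylcyclohexane-1,3-dione | CC1C(=O)CCCC1=O | starting material
2 | formaldehyde | C=O | starting material
3 | 2-(hydroxymethyl)-2-methylcyclohexane-1,3-dione | CC1(CO)C(=O)CCCC1=O | intermediate
4 | 2-[(tert-butyldimethylsilyloxy)methyl]-2-methylcyclohexane-1,3-dione | CC1(CO[Si](C)(C)C(C)(C)C)C(=O)CCCC1=O | intermediate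
5 | (2S,3S)-2-[(tert-butyldimethylsilyloxy)methyl]-3-hydroxy-2-methylcyclohexan-1-one | O=C1CCC[C@H](O)[C@]1(C)CO[Si](C)(C)C(C)(C)C | intermediate
6 | (2S,3S)-2-[(tert-butyldimethylsilyloxy)methyl]-2-methyl-3-(triisopropylsilyloxy)cyclohexan-1-one | O=C1CCC[C@H](O[Si](C(C)C)(C(C)C)C(C)C)[C@]1(C)CO[Si](C)(C)C(C)(C)C | intermediate
7 | (2S,3S)-2-[(tert-butyldimethylsilyloxy)methyl]-2,6-dimethyl-3-(triisopropylsilyloxy)cyclohexan-1-one (C6 epimers) | O=C1C(C)CC[C@H](O[Si](C(C)C)(C(C)C)C(C)C)[C@]1(C)CO[Si](C)(C)C(C)(C)C | intermediate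
8 | (5S,6S)-6-[(tert-butyldimethylsilyloxy)methyl]-2,6-dimethyl-5-(triisopropylsilyloxy)cyclohex-1-en-1-yl trifluoromethanesulfonate | CC1=C(OS(=O)(=O)C(F)(F)F)[C@@](C)(CO[Si](C)(C)C(C)(C)C)[C@@H](O[Si](C(C)C)(C(C)C)C(C)C)CC1 | intermediate
9 | tributyl(vinyl)stannane | C=C[Sn](CCCC)(CCCC)CCCC | starting material
10 | tert-butyl{[(1S,6S)-1,3-dimethyl-6-(triisopropylsilyloxy)-2-vinylcyclohex-2-en-1-yl]methoxy}dimethylsilane | C=CC1=C(C)CC[C@H](O[Si](C(C)C)(C(C)C)C(C)C)[C@]1(C)CO[Si](C)(C)C(C)(C)C | intermediate
11 | but-2-yne-1,4-diol | OCC#CCO | starting material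
12 | 4-(tert-butyldimethylsilyloxy)but-2-yn-1-ol | OCC#CCO[Si](C)(C)C(C)(C)C | intermediate
13 | 4-(tert-butyldimethylsilyloxy)but-2-ynal | O=CC#CCO[Si](C)(C)C(C)(C)C | intermediate
14 | 17,19-bis(tert-butyldimethylsilyloxy)-3β-(triisopropylsilyloxy)-12,13,14,15,16-pentanorlabda-5,8-dien-11-al | O=CC1=C(CO[Si](C)(C)C(C)(C)C)CC=C2[C@]1(C)CC[C@H](O[Si](C(C)C)(C(C)C)C(C)C)[C@]2(C)CO[Si](C)(C)C(C)(C)C | intermediate
15 | (5α)-17,19-bis(tert-butyldimethylsilyloxy)-3β-(triisopropylsilyloxy)-12,13,14,15,16-pentanorlabd-8-en-11-al | O=CC1=C(CO[Si](C)(C)C(C)(C)C)CC[C@@H]2[C@]1(C)CC[C@H](O[Si](C(C)C)(C(C)C)C(C)C)[C@]2(C)CO[Si](C)(C)C(C)(C)C | intermediate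
16 | (5α)-17,19-bis(tert-butyldimethylsilyloxy)-3β-(triisopropylsilyloxy)-12,13,14,15,16-pentanorlabd-8-en-11-ol | OCC1=C(CO[Si](C)(C)C(C)(C)C)CC[C@@H]2[C@]1(C)CC[C@H](O[Si](C(C)C)(C(C)C)C(C)C)[C@]2(C)CO[Si](C)(C)C(C)(C)C | intermediate
17 | (5α)-11-bromo-17,19-bis(tert-butyldimethylsilyloxy)-3β-(triisopropylsilyloxy)-12,13,14,15,16-pentanorlabd-8-ene | BrCC1=C(CO[Si](C)(C)C(C)(C)C)CC[C@@H]2[C@]1(C)CC[C@H](O[Si](C(C)C)(C(C)C)C(C)C)[C@]2(C)CO[Si](C)(C)C(C)(C)C | intermediate
18 | methyl acetoacetate | COC(=O)CC(C)=O | starting material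
19 | methyl 17,19-bis(tert-butyldimethylsilyloxy)-13-oxo-3β-(triisopropylsilyloxy)-16-norlabd-8-en-15-oate | COC(=O)CC(=O)CCC1=C(CO[Si](C)(C)C(C)(C)C)CC[C@@H]2[C@]1(C)CC[C@H](O[Si](C(C)C)(C(C)C)C(C)C)[C@]2(C)CO[Si](C)(C)C(C)(C)C | intermediate
20 | methyl (13Z)-17,19-bis(tert-butyldimethylsilyloxy)-13-(diethoxyphosphoryloxy)-3β-(triisopropylsilyloxy)-16-norlabda-8,13-dien-15-oate | COC(=O)/C=C(\OP(=O)(OCC)OCC)CCC1=C(CO[Si](C)(C)C(C)(C)C)CC[C@@H]2[C@]1(C)CC[C@H](O[Si](C(C)C)(C(C)C)C(C)C)[C@]2(C)CO[Si](C)(C)C(C)(C)C | intermediate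
21 | methyl (13E)-17,19-bis(tert-butyldimethylsilyloxy)-3β-(triisopropylsilyloxy)labda-8,13-dien-15-oate | COC(=O)/C=C(\C)CCC1=C(CO[Si](C)(C)C(C)(C)C)CC[C@@H]2[C@]1(C)CC[C@H](O[Si](C(C)C)(C(C)C)C(C)C)[C@]2(C)CO[Si](C)(C)C(C)(C)C | intermediate
22 | methyl (13E)-17,19-dihydroxy-3β-(triisopropylsilyloxy)labda-8,13-dien-15-oate | COC(=O)/C=C(\C)CCC1=C(CO)CC[C@@H]2[C@]1(C)CC[C@H](O[Si](C(C)C)(C(C)C)C(C)C)[C@]2(C)CO | intermediate
23 | methyl (13E)-19-hydroxy-17-[1-(2-nitrophenylsulfonyl)hydrazinyl]-3β-(triisopropylsilyloxy)labda-8,13-dien-15-oate | COC(=O)/C=C(\C)CCC1=C(CN(N)S(=O)(=O)c3ccccc3[N+](=O)[O-])CC[C@@H]2[C@]1(C)CC[C@H](O[Si](C(C)C)(C(C)C)C(C)C)[C@]2(C)CO | intermediate (not isolated)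
24 | methyl (13E)-17-diazenyl-19-hydroxy-3β-(triisopropylsilyloxy)labda-8,13-dien-15-oate | COC(=O)/C=C(\C)CCC1=C(CN=N)CC[C@@H]2[C@]1(C)CC[C@H](O[Si](C(C)C)(C(C)C)C(C)C)[C@]2(C)CO | intermediate (not isolated)
25 | methyl (13E)-19-hydroxy-3β-(triisopropylsilyloxy)labda-8(17),13-dien-15-oate | C=C1CC[C@@H]2[C@](C)(CC[C@H](O[Si](C(C)C)(C(C)C)C(C)C)[C@]2(C)CO)[C@H]1CC/C(C)=C/C(=O)OC | intermediate
26 | methyl (13E)-19-oxo-3β-(triisopropylsilyloxy)labda-8(17),13-dien-15-oate | C=C1CC[C@@H]2[C@](C)(CC[C@H](O[Si](C(C)C)(C(C)C)C(C)C)[C@]2(C)C=O)[C@H]1CC/C(C)=C/C(=O)OC | intermediate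
27 | (13E)-15-methoxy-15-oxo-3β-(triisopropylsilyloxy)labda-8(17),13-dien-19-oic acid | C=C1CC[C@@H]2[C@](C)(CC[C@H](O[Si](C(C)C)(C(C)C)C(C)C)[C@]2(C)C(=O)O)[C@H]1CC/C(C)=C/C(=O)OC | intermediate
28 | (13E)-3β-hydroxy-15-methoxy-15-oxolabda-8(17),13-dien-19-oic acid | C=C1CC[C@@H]2[C@](C)(CC[C@H](O)[C@]2(C)C(=O)O)[C@H]1CC/C(C)=C/C(=O)OC | intermediate (not isolated)
29 | (13E)-3β-hydroxylabda-8(17),13-diene-15,19-dioic acid | C=C1CC[C@@H]2[C@](C)(CC[C@H](O)[C@]2(C)C(=O)O)[C@H]1CC/C(C)=C/C(=O)O | intermediate
30 | 3β-acetoxy-agathic acid | C=C1CC[C@@H]2[C@](C)(CC[C@H](OC(C)=O)[C@]2(C)C(=O)O)[C@H]1CC/C(C)=C/C(=O)O | target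

Total step count: 22.
Longest linear sequence: 20 steps (steps 1–7 and 10–22, from compound 1); steps 8–9 make the ynal in a side branch.

Steps most likely to fail

Step 10. The cycloaddition at the tetrasubstituted terminus C10 may be slower than thermal polymerisation of the mono-activated ynal, and control of orientation may erode at the temperature then needed. The fallback sets out from diene 10 and comes back at alcohol 16. The diene 10 is heated with dimethyl but-2-ynedioate (neat, 110 °C), a symmetrical, doubly activated alkyne known to add to this diene class and posing no question of orientation, to give the bicyclic diene diester F1. Hydrogenation (H2, Pd/C, EtOAc) should give the trans-fused diester F2, and reduction with LiAlH4 (THF, 0 °C) the 11,17-diol F3. Silylation of the less hindered C17 hydroxyl (TBSCl, imidazole, CH2Cl2, −20 °C; the C11 hydroxyl is flanked by the quaternary C10) then rejoins the route at 16.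

Step 18. Hydrogen transfer within the diazene may occur in part to the β face of C9, or the sulfonylhydrazide may decompose before the Mitsunobu coupling is complete. The fallback sets out from diol 22 and comes back at 25. The allylic C17 hydroxyl of 22 is converted selectively into the allylic methyl carbonate F4 (ClCO2Me, pyridine, CH2Cl2, −20 °C). This is submitted to palladium-catalysed formate hydrogenolysis (Pd(OAc)2, PBu3, HCO2H, Et3N, THF, 60 °C): zerovalent palladium formed in the flask ionises the carbonate, the π-allyl complex sits on the open α face, and hydride from the formate passes from the metal to the more substituted terminus C9. This should give 25 with the exocyclic alkene and 9α-H.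

Step 3. The reduction may take the other enantiotopic carbonyl or the face syn to the silyloxymethyl arm, or run on to the diol. The fallback sets out from dione 3 and comes back at 5. The unprotected dione 3 is reduced with whole-cell baker's yeast (sucrose, water, 30 °C), a biocatalytic desymmetrisation long used for 2,2-disubstituted cyclohexane-1,3-diones, and is expected to give the (2S,3S)-dihydroxy ketone F5. Silylation of its primary hydroxyl (TBSCl, imidazole, DMF, 0 °C) gives 5.

Further compounds
F1 | step 10 | dimethyl 19-(tert-butyldimethylsilyloxy)-3β-(triisopropylsilyloxy)-12,13,14,15,16-pentanorlabda-5,8-diene-11,17-dioate | COC(=O)C1=C(C(=O)OC)CC=C2[C@]1(C)CC[C@H](O[Si](C(C)C)(C(C)C)C(C)C)[C@]2(C)CO[Si](C)(C)C(C)(C)C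
F2 | step 10 | dimethyl (5α)-19-(tert-butyldimethylsilyloxy)-3β-(triisopropylsilyloxy)-12,13,14,15,16-pentanorlabd-8-ene-11,17-dioate | COC(=O)C1=C(C(=O)OC)CC[C@@H]2[C@]1(C)CC[C@H](O[Si](C(C)C)(C(C)C)C(C)C)[C@]2(C)CO[Si](C)(C)C(C)(C)C
F3 | step 10 | (5α)-19-(tert-butyldimethylsilyloxy)-3β-(triisopropylsilyloxy)-12,13,14,15,16-pentanorlabd-8-ene-11,17-diol | OCC1=C(CO)CC[C@@H]2[C@]1(C)CC[C@H](O[Si](C(C)C)(C(C)C)C(C)C)[C@]2(C)CO[Si](C)(C)C(C)(C)C
F4 | step 18 | methyl (13E)-19-hydroxy-17-(methoxycarbonyloxy)-3β-(triisopropylsilyloxy)labda-8,13-dien-15-oate | COC(=O)/C=C(\C)CCC1=C(COC(=O)OC)CC[C@@H]2[C@]1(C)CC[C@H](O[Si](C(C)C)(C(C)C)C(C)C)[C@]2(C)CO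
F5 | step 3 | (2S,3S)-3-hydroxy-2-(hydroxymethyl)-2-methylcyclohexan-1-one | O=C1CCC[C@H](O)[C@]1(C)CO
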